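The route rests on cutting the side chain between the allylic CH2 beside the methylidene-bearing carbon and the CH2 beside the secondary carbinol carbon. A tin-mediated radical allylation makes this bond in the last step: the primary radical from an unprotected, enantiopure iodo diol adds to the =CH2 end of an allylstannane that already carries the 7-methoxy-2H-chromen-2-one ring, and loss of Bu3Sn• regenerates the methylidene. The step exploits the C(=CH2)–CH2 unit of the chain: both allyl termini are CH2, so the allyl shift is invisible. The carbinol stereocentre comes from methyl (S)-glycidate and is never touched; lactone and hydroxyls need no protection.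

Key step: step 5

Assumption: 8-hydroxy-7-methoxy-2H-chromen-2-one (daphnetin 7-methyl ether) and methyl (S)-glycidate are taken as purchasable.

**Step 1**
Reactants: 1 3-methylbut-3-en-1-ol (isoprenol)
Product: 3 3-[(tributylstannyl)methyl]but-3-en-1-ol, via isoprenol dianion 2 (not isolated)
Conditions: n-BuLi (2.1 equiv), TMEDA, Et2O/hexane, 0 °C → rt; then Bu3SnCl (1.0 equiv), THF, −78 → 0 °C; H2O
Reagents that add atoms: tributyltin chloride CCCC[Sn](Cl)(CCCC)CCCC
Why: Alkoxide-directed allylic lithiation of the methyl group should give a 2-substituted allyllithium whose two termini are both CH2, and electrophilic stannylation of this organolithium on carbon can therefore give only one constitution.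

**Step 2**
Reactants: 3 3-[(tributylstannyl)methyl]but-3-en-1-ol; 4 8-hydroxy-7-methoxy-2H-chromen-2-one
Product: 5 7-methoxy-8-({3-[(tributylstannyl)methyl]but-3-en-1-yl}oxy)-2H-chromen-2-one
Conditions: PPh3, DIAD (added last, dropwise), THF, 0 °C → rt
Reagents that add atoms: none
Why: Mitsunobu etherification: the primary alcohol is activated as its oxyphosphonium ion and displaced by the acidic phenoxide of 4 under neutral conditions that the lactone and the allylstannane should tolerate, DIAD being consumed by PPh3 before it can attack the stannane.

**Step 3**
Reactants: 6 methyl (2S)-oxirane-2-carboxylate (methyl (S)-glycidate)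
Product: 8 2-[(2S)-oxiran-2-yl]propan-2-ol, via epoxy ketone 7 (not isolated)
Conditions: MeMgCl (2.2 equiv), THF, −78 → −30 °C; aq NH4Cl
Reagents that add atoms: methylmagnesium chloride C[Mg]Cl
Why: Double Grignard addition to an ester: at low temperature the ester and ketone carbonyls should react far faster than the oxirane, the chloride counter-ion limits halohydrin formation, and the oxirane C–H is not enolised, so the (S) centre is carried over unchanged.

**Step 4**
Reactants: 8 2-[(2S)-oxiran-2-yl]propan-2-ol
Product: 9 (2R)-1-iodo-3-methylbutane-2,3-diol
Conditions: LiI, AcOH, THF, 0 °C → rt, dark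
Reagents that add atoms: lithium iodide [Li+].[I-]
Why: Acid-assisted SN2 opening of a terminal epoxide by iodide at the unsubstituted CH2 (halohydrin formation) leaves the C–O bond at the stereocentre intact, so the configuration is retained; the descriptor becomes R only because CH2I outranks the carbinol carbon.

**Step 5**
Reactants: 5 7-methoxy-8-({3-[(tributylstannyl)methyl]but-3-en-1-yl}oxy)-2H-chromen-2-one; 9 (2R)-1-iodo-3-methylbutane-2,3-diol
Product: 10 8-{[(6S)-6,7-dihydroxy-7-methyl-3-methylideneoctyl]oxy}-7-methoxy-2H-chromen-2-one
Conditions: 9 (1.5 equiv), AIBN (0.2 equiv, in portions), degassed PhH, 80 °C, dark; aq KF work-up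
Reagents that add atoms: none
Why: Keck radical allylation (SH2' chain): Bu3Sn• abstracts iodine from 9, the primary β-hydroxyalkyl radical adds to the =CH2 terminus of the allylstannane in 5, and the tertiary β-stannyl radical fragments to the methylidene alkene and Bu3Sn•, which carries the chain. The closest known reaction type is the radical allylation of alkyl iodides with 2-substituted allyltributylstannanes. No ring is closed and no stereocentre is formed; the carbinol centre of 9 lies β to the radical carbon, has no bond broken, and should be carried over unchanged. The step needs chemoselectivity for the allylstannane over the coumarin C3=C4 bond, which the electron-rich 1,1-disubstituted stannyl alkene and the donor-deactivated, 1,2-disubstituted lactone alkene should secure; thermal initiation in the dark avoids coumarin photodimerisation. Because both termini of the 2-substituted allyl unit are CH2, the allyl transposition changes nothing in the constitution, and the free hydroxyls are inert to the radical chain.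

**Compound list**
1 | 3-methylbut-3-en-1-ol (isoprenol) | CC(=C)CCO | starting material
2 | dilithium salt of 3-methylbut-3-en-1-ol, lithiated at O and at the allylic methyl carbon (isoprenol dianion) | [Li]CC(=C)CCO[Li] | intermediate
3 | 3-[(tributylstannyl)methyl]but-3-en-1-ol | CCCC[Sn](CCCC)(CCCC)CC(=C)CCO | intermediate
4 | 8-hydroxy-7-methoxy-2H-chromen-2-one | COc1ccc2ccc(=O)oc2c1O | starting material
5 | 7-methoxy-8-({3-[(tributylstannyl)methyl]but-3-en-1-yl}oxy)-2H-chromen-2-one | CCCC[Sn](CCCC)(CCCC)CC(=C)CCOc1c(OC)ccc2ccc(=O)oc12 | intermediate
6 | methyl (2S)-oxirane-2-carboxylate | COC(=O)[C@@H]1CO1 | starting material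
7 | 1-[(2S)-oxiran-2-yl]ethan-1-one (epoxy ketone) | CC(=O)[C@@H]1CO1 | intermediate
8 | 2-[(2S)-oxiran-2-yl]propan-2-ol | CC(C)(O)[C@@H]1CO1 | intermediate
9 | (2R)-1-iodo-3-methylbutane-2,3-diol | CC(C)(O)[C@@H](O)CI | intermediate
10 | 8-{[(6S)-6,7-dihydroxy-7-methyl-3-methylideneoctyl]oxy}-7-methoxy-2H-chromen-2-one | C=C(CCOc1c(OC)ccc2ccc(=O)oc12)CC[C@H](O)C(C)(C)O | target

Total step count: 5
Longest linear sequence: 3 steps (steps 1, 2, 5 or steps 3, 4, 5)

**Steps most likely to fail**

1. Step 5. The radical chain may be short, and the alkyl radical may add to the coumarin C3=C4 bond or be lost before it meets the allylstannane. Tin residues may also be hard to part from the polar diol. The fallback forms the same C–C bond by polar epoxide opening and attaches the coumarin last. It sets out from 8: silylation of the tertiary hydroxyl (TESOTf, 2,6-lutidine, CH2Cl2, −78 °C) should give triethyl{[2-((2S)-oxiran-2-yl)propan-2-yl]oxy}silane F1. The dianion 2, made from 1 as in step 1, should open F1 at its CH2 (THF, −78 → 0 °C) to give (6S)-7-methyl-3-methylidene-7-[(triethylsilyl)oxy]octane-1,6-diol F2. TBAF in THF should then remove silicon, also if it has migrated to the neighbouring oxygen, and give (6S)-7-methyl-3-methylideneoctane-1,6,7-triol F3. Mitsunobu etherification of the primary hydroxyl of F3 with 4 (PPh3, DIAD, THF, 0 °C), the hindered secondary and the tertiary hydroxyl staying free, comes back to the route at 10.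

2. Step 2. The tin group may be lost by protonolysis or by attack of the azodicarboxylate on the electron-rich allylstannane, and the activated homoallylic alcohol may eliminate to a diene. The fallback replaces the redox condensation by a two-stage alkylation. It sets out from 3: sulfonylation (TsCl, Et3N, DMAP, CH2Cl2, 0 °C) should give 3-[(tributylstannyl)methyl]but-3-en-1-yl 4-methylbenzenesulfonate F4. Williamson etherification of 4 with F4 (K2CO3, DMF, 50 °C) comes back to the route at 5.

3. Step 3. The oxirane may be opened by the Grignard reagent or by halide, and the small, volatile, water-soluble product may be lost on isolation. The fallback opens the ring before the carbinol is built, so that no organomagnesium meets an epoxide and every intermediate is non-volatile. It sets out from 6: LiBr, AcOH, THF should open the oxirane at C3 to give methyl (2R)-3-bromo-2-hydroxypropanoate F5. MeMgCl (3.3 equiv, THF, −78 → 0 °C) should convert the ester into the tertiary carbinol and give (2R)-1-bromo-3-methylbutane-2,3-diol F6. Finkelstein exchange (NaI, butan-2-one, reflux) comes back to the route at 9.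

**Further compounds**
F1 | step 5 | triethyl{[2-((2S)-oxiran-2-yl)propan-2-yl]oxy}silane | CC[Si](CC)(CC)OC(C)(C)[C@@H]1CO1
F2 | step 5 | (6S)-7-methyl-3-methylidene-7-[(triethylsilyl)oxy]octane-1,6-diol | C=C(CCO)CC[C@H](O)C(C)(C)O[Si](CC)(CC)CC
F3 | step 5 | (6S)-7-methyl-3-methylideneoctane-1,6,7-triol | C=C(CCO)CC[C@H](O)C(C)(C)O
F4 | step 2 | 3-[(tributylstannyl)methyl]but-3-en-1-yl 4-methylbenzenesulfonate | Cc1ccc(cc1)S(=O)(=O)OCCC(=C)C[Sn](CCCC)(CCCC)CCCC
F5 | step 3 | methyl (2R)-3-bromo-2-hydroxypropanoate | COC(=O)[C@@H](O)CBr
F6 | step 3 | (2R)-1-bromo-3-methylbutane-2,3-diol | CC(C)(O)[C@@H](O)CBr
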